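The north run, charged with 0.47 equiv of coupling partner, stops short of 50% conversion if partner is spent one for one with starting material. Any question at that conversion therefore needs a bigger charge, and the flask takes 0.700 equiv, still the limiting reagent. The decision is what to raise in the run after it, partner or free catalyst.

| setting | north | north-east | east | flask |
|---|---|---|---|---|
| starting material | 0.050 M | 0.050 M | 0.025 M | 0.050 M |
| coupling partner | 0.47 equiv | 1 equiv | 0.70 equiv | 0.700 equiv |
| free catalyst | 0.1 mol% | 0.1 mol% | 0.1 mol% | 0.1 mol% |
| remark | run made earlier | run made earlier | run made earlier |  |

| run | time / h | target / % | starting material / % |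
|---|---|---|---|
| north | 6.00 | 2 | 94 |
| north | 15.0 | 10 | 86 |
| north | 20.0 | 14 | 83 |
| north | 30.0 | 22 | 79 |
| north | 40.0 | 31 | 74 |
| north | 50.0 | 33 | 68 |
| north-east | 4.00 | 5 | 99 |
| north-east | 6.00 | 7 | 94 |
| north-east | 8.00 | 1 | 95 |
| north-east | 15.0 | 14 | 83 |
| north-east | 20.0 | 16 | 83 |
| north-east | 30.0 | 28 | 74 |
| north-east | 50.0 | 38 | 61 |
| east | 4.00 | 4 | 100 |
| east | 12.0 | 7 | 92 |
| east | 20.0 | 15 | 91 |
| east | 30.0 | 16 | 86 |
| east | 50.0 | 26 | 71 |

(readings scatter by 2 percentage points)

- apparent order in coupling partner when 50% of the starting material are converted (percent change of the rate of making target for one percent more coupling partner charged)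
- apparent order in free catalyst when 50% of the starting material are converted (percent change of the rate of making target for one percent more free catalyst charged)
- factor on the rate of making target when 50% of the starting material are converted if free catalyst is charged twice over



Take the charge leverage, the charge divided by what is left of it at the conversion you look at, with lev as 3.50. At 50% conversion the flask holds [coupling partner] = 0.0100 M, so one percent more charge raises that remainder by 3.50 percent. In the north-east run the same ratio is 2.00.

North and north-east gave 33% and 38% target at 50.0 h. That reads as a local order in partner of 0.187, a reading with a scatter of 2 percentage points on each point. Through the leverage, my estimate for the order on the charge is 0.654. No run varied free catalyst, so I take first order as a prior. Since 0.654 is smaller than 1, I would raise catalyst and leave the partner charge alone.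

The forecast gives 0.7 for partner, 0.95 for catalyst and a factor of 1.9 on doubling catalyst, warning that “saturation may weaken as the partner runs low”.

The flask gives 1.3 for coupling partner. For free catalyst it gives 1.2, and a factor of 2.20 on doubling. The order in partner stands above the order in catalyst, but it is a slope for one percent more, and the leverage is down to 2.00 at the north-east charge. Free catalyst stays the thing to raise in the next run.

    coupling partner + free catalyst → catalyst intermediate A (k = 1300 M⁻¹ h⁻¹)
    catalyst intermediate A → catalyst intermediate B (k = 34.0 h⁻¹)
    catalyst intermediate B ⇌ released group + catalyst intermediate C (K = 0.380 M, k = 120 h⁻¹)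
    starting material + catalyst intermediate C ⇌ catalyst intermediate D (K = 15.0 M⁻¹, k = 860 M⁻¹ h⁻¹)
    catalyst intermediate D → free catalyst + target (k = 130 h⁻¹)
    coupling partner + catalyst intermediate B ⇌ idle complex, settled at all times (K = 33.0 M⁻¹)
    catalyst intermediate A + released group → spent catalyst (k = 0.910 M⁻¹ h⁻¹)

Divide the flask's 1.3 by the leverage and you get a local order of 0.371 at 50% conversion, larger than the 0.187 read from the earlier runs. The order in free catalyst stands above first order, and one effect on it is the turning of catalyst intermediate A and released group into spent catalyst. The simulated run without that step has an order in free catalyst of 1.0, against the flask's 1.2.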